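The numbers of this flask were set for the occasion; what happens was integrated by code.

**Two flasks.** Follow one molecule of J through its forks, in two flasks that differ in their J charge.

in all of them: D 30 mM; time 6.0 h
- Tuesday's: J 0.50 M
- Monday's: J 0.15 M

    J → Z (k1 = 0.0017 min⁻¹)
    J + D → Q + L (k2 = 0.078 M⁻¹ min⁻¹)
    J + Q → L + Q, rate k3*[Q]*[J] (k3 = 0.025 M⁻¹ min⁻¹)

- the average divides the monomer in chains by the number of chains begun, living and dead together
- run time (Tuesday's): 6.0 h

1. which of the two ends with the longer chains by the average number of monomer units in a chain (chains begun, living or dead) ("neither" if they lie within 10%) (Tuesday's / Monday's / neither)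
2. average number of monomer units in a chain (chains begun, living or dead) at the end, Tuesday's
3. average number of monomer units in a chain (chains begun, living or dead) at the end, Monday's

**The fork.** With J held at its charge, the time constant of D is 25.6 min on Tuesday's and 85.5 min on Monday's, against 408 min for J, so I take Q at the D charge from early on. J then decays pseudo-first-order through two exits, to Z or into a chain. The growth rate constant times Q, over that plus the rate constant to Z, gives 30.6%, the chain share: the chance that a reacting J ends in a chain.

**The length.** With Q held at the D charge, the two exits give J the same time constant in both flasks, so my estimate puts the reacted fraction at 58.6% in each by the end; it counts no separate exit for J + D, whose share depends on the J charge. The D charge is 6.00% of the J charge on Tuesday's and 20.0% on Monday's. Each chain takes one J for its first unit, and the chain share of the remaining reacted J adds to it. That gives 3.68 for Tuesday's and 1.59 for Monday's.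

**Turned round.** For "neither", Monday's, with the same J in chains, would have to begin chains on under 47.5% of its D. Reckoned the same way, 93.9% of that D begins one, so I commit to Tuesday's.

**The forecast.** It gives 3.55 and 1.55, so Tuesday's, both slightly below my figures. Tuesday's, it says, “leaves plenty of J for the slow propagation step”.

**The result.** The simulation gives 3.55 for Tuesday's and 1.56 for Monday's, so Tuesday's. On Tuesday's, D stood at 0.419% of its charge after 3.00 h and Q at 99.6% of the D charge, while J went on to Z and into chains; at 2.34 h the Z exit read 2.3 times the chain exit, where the chain share gives 2.27. On Monday's, chains went on beginning beside growth, D falling from 20.7% after 3.00 h to 8.10% after 6.00 h, with Q ending at 91.9% of the D charge.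

**Second flask.** Take Tuesday's with 0.12 M of D. The chain share becomes 63.8%, the reacted fraction 81.6%, and the length 2.53. The simulation gives 2.52.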